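**Plan**
Numbering: the target is read as an octahydroazulene (C3 hydroxyisopropyl, C3a/C8a ring fusion, C5 CO2H, C6 ring C=O, C7 acetonyl, C8 enol ester arm); intermediates keep these numbers.
Retrosynthesis: C6–C7 is cut first (acyl radical at C6 onto an enone whose β-carbon is C7; the ring ketone and the acetonyl ketone are a 1,4-dicarbonyl pair). Then the enone C=C (cross metathesis), the enol ester C–O (copper coupling), C5–C6 (carbonylation), C4=C5 (iodo-Wittig) and C8–C8a (anionic oxy-Cope) lead back to (S)-α-terpineol.
Forward: the cyclopentane comes first (ring contraction of terpineol), both C8 arms and the C4=C5 arm are built on it in open-chain form, and the cycloheptenone ring is closed last.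
Stereochemistry: C3 from terpineol; C8a and C8 from a chair oxy-Cope on the face anti to the C3 substituent; C3a by equilibration into a cis-fused lactol (temporary ring); C7 in the ring closure, directed by C8.
Enabling feature: the arms on C3a and C8a are trans on the cyclopentane, so the (Z)-acyl arm reaches the enone only through C6 (trans-fused seven-membered ring); closure through C4 would need a trans-fused bicyclo[3.3.0]octane.

Key step: step 15

Remark: PhSeSnBu3 is taken as a known reagent (from PhSeSePh, NaBH4 and Bu3SnCl); 1, 6, 8, 14, 18, 21 and 23 are catalogue compounds.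

Step 1
Reactants: 1 (S)-α-terpineol
Product: 2 triethylsilyl ether of 1
Conditions: TESOTf, 2,6-lutidine, CH2Cl2, 0 °C
Reagents that add atoms: triethylsilyl trifluoromethanesulfonate, CC[Si](CC)(CC)OS(=O)(=O)C(F)(F)F
Why: Silylation of the tertiary alcohol with a silyl triflate and a hindered base is standard and keeps the hydroxyl from closing onto the aldehydes of steps 2 to 5 as a lactol.

Step 2
Reactants: 2 triethylsilyl ether of 1
Product: 4 (3S)-6-oxo-3-[2-(triethylsilyloxy)propan-2-yl]heptanal, via secondary ozonide 3 (not isolated)
Conditions: O3, CH2Cl2, −78 °C; PPh3, −78 °C to rt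
Reagents that add atoms: ozone, [O-][O+]=O
Why: Ozonolysis with reductive work-up cleaves the only C=C to the keto aldehyde and leaves the stereocentre (the future C3) untouched.

Step 3
Reactants: 4 keto aldehyde
Product: 5 (5S)-2-methyl-5-[2-(triethylsilyloxy)propan-2-yl]cyclopent-1-ene-1-carbaldehyde
Conditions: piperidine (cat.), AcOH (cat.), PhH, 60 °C
Reagents that add atoms: none
Why: Amine-catalysed intramolecular aldol condensation (enamine of the aldehyde onto the methyl ketone, then dehydration) contracts the six-membered ring to the cyclopentene carbaldehyde, in which C4, C3a, C8a and its methyl group are in place.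

Step 4
Reactants: 5 cyclopentene carbaldehyde; 6 allylmagnesium bromide
Product: 7 homoallylic carbinol (both C4 epimers)
Conditions: THF, −78 °C; aq NH4Cl
Reagents that add atoms: none
Why: Grignard 1,2-addition to the hindered enal builds the 1,5-dien-3-ol, and the carbinol centre needs no control because it becomes the C4 carbonyl carbon again in step 6.

Step 5
Reactants: 7 homoallylic carbinol; 8 acrolein diethyl acetal
Product: 9 (E)-allylic acetal carbinol
Conditions: second-generation Hoveyda–Grubbs catalyst (5 mol %), CH2Cl2, 40 °C
Reagents that add atoms: none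
Why: Olefin cross metathesis of the only terminal alkene with an allylic acetal should give the (E)-alkene, which brings in the future C8 with its masked formyl arm, while the tetrasubstituted ring alkene does not react.

Step 6
Reactants: 9 (E)-allylic acetal carbinol
Product: 13 cis-fused C4 lactol (anomer mixture), via potassium alkoxide 10 (not isolated), via potassium enolate 11 (not isolated), via silyl ether aldehyde 12 (not isolated)
Conditions: KH, 18-crown-6, THF, 0 °C to rt; MeOH (1 equiv); TBAF, 40 °C; aq NH4Cl
Reagents that add atoms: none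
Why: Anionic oxy-Cope rearrangement through a chair transition state on the cyclopentene face anti to the C3 silyloxyisopropyl group makes the C8–C8a bond (quaternary C8a; C8 fixed by the (E)-alkene with the acetal arm equatorial), and fluoride then frees the tertiary hydroxyl while the basic medium epimerises the aldehyde, so that only the C3a epimer able to close the cis-fused five-membered lactol accumulates and C3a is set under thermodynamic control.

Step 7
Reactants: 14 tert-butyl (triphenyl-λ5-phosphanylidene)acetate
Product: 15 tert-butyl iodo(triphenyl-λ5-phosphanylidene)acetate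
Conditions: I2, K2CO3, MeOH, 0 °C
Reagents that add atoms: iodine, II
Why: Halogenation of the stabilised ylide, followed by deprotonation of the iodophosphonium salt by carbonate, should give the isolable α-iodo ylide.

Step 8
Reactants: 13 cis-fused C4 lactol; 15 α-iodo ylide
Product: 16 hydroxy (Z)-iodoacrylate
Conditions: PhCO2H (cat.), PhMe, 80 °C
Reagents that add atoms: none
Why: Wittig olefination of the lactol through its open hydroxy aldehyde with the stabilised α-iodo ylide places the ester trans and the iodine cis to C3a, the (Z)-iodoacrylate that the ring needs, under neutral conditions that should leave C3a untouched.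

Step 9
Reactants: 16 hydroxy (Z)-iodoacrylate
Product: 17 C8 aldehyde
Conditions: PPTS (cat.), acetone/H2O, 40 °C
Reagents that add atoms: water, O
Why: Mild acid hydrolysis of the diethyl acetal frees the formyl group on C8 without base, so the α-vinyl aldehyde should be neither epimerised nor conjugated and the tert-butyl ester survives.

Step 10
Reactants: 17 C8 aldehyde; 18 2-(dichloromethyl)-4,4,5,5-tetramethyl-1,3,2-dioxaborolane
Product: 19 (E)-alkenyl pinacol boronate
Conditions: CrCl2, LiI, THF, rt
Reagents that add atoms: none
Why: Takai–Utimoto olefination with the geminal dichromium reagent converts the hindered aldehyde into the (E)-alkenylboronate under non-basic conditions, and divalent chromium without a nickel co-catalyst should not touch the vinyl iodide.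

Step 11
Reactants: 19 (E)-alkenyl pinacol boronate
Product: 20 potassium (E)-alkenyltrifluoroborate
Conditions: KHF2, MeOH/H2O, rt
Reagents that add atoms: potassium hydrogen difluoride, [K+].F[H-]F
Why: Exchange of pinacol for fluoride gives the stable trifluoroborate needed for the copper coupling with retention of the (E) geometry.

Step 12
Reactants: 20 potassium (E)-alkenyltrifluoroborate; 21 3-methylbut-2-enoic acid
Product: 22 (E)-enol ester
Conditions: CuBr (10 mol %), DMAP (20 mol %), 4 Å MS, O2 (1 atm), MeCN, 60 °C
Reagents that add atoms: none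
Why: Chan–Lam-type oxidative copper-catalysed C–O coupling of an alkenyltrifluoroborate with a carboxylic acid is stereoretentive and should give the (E)-enol ester directly, the hindered tertiary alcohol being inert.

Step 13
Reactants: 22 (E)-enol ester; 23 but-3-en-2-one
Product: 24 enone iodoacrylate
Conditions: second-generation Hoveyda–Grubbs catalyst (10 mol %), CH2Cl2, 40 °C
Reagents that add atoms: none
Why: Cross metathesis of the only monosubstituted alkene with methyl vinyl ketone should give the (E)-enone with C7 as its β-carbon, the enol ester and the trisubstituted alkenes being poor metathesis partners.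

Step 14
Reactants: 24 enone iodoacrylate
Product: 25 (Z)-selenoester
Conditions: Pd(PPh3)4 (5 mol %), CO (20 atm), PhMe, 80 °C
Reagents that add atoms: carbon monoxide, [C-]#[O+]; tributyl(phenylselanyl)stannane, CCCC[Sn](CCCC)(CCCC)[Se]c1ccccc1
Why: Palladium-catalysed carbonylative Stille-type coupling of the vinyl iodide with the tin selenolate introduces C6 as the selenoester with retention of alkene geometry, the CO pressure favouring CO insertion over Heck insertion of the tethered alkenes.

Step 15
Reactants: 25 (Z)-selenoester
Product: 27 tert-butyl ester of the target, via acyl radical 26 (not isolated)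
Conditions: (TMS)3SiH (1.3 equiv, syringe pump), AIBN (cat.), PhH (5 mM), 80 °C
Reagents that add atoms: none
Why: The tris(trimethylsilyl)silyl radical abstracts the phenylselanyl group to give the (E)-configured α,β-unsaturated acyl radical 26 at C6, which adds to C7, the β-carbon of the (E)-enone, and the α-keto radical formed takes a hydrogen atom from the silane to carry the chain. The closest known reaction type is the acyl selenide route to acyl radicals and their exo cyclisation onto enones and enoates, including 7-exo closures to seven-membered ketones. The cycloheptenone closes in the 7-exo-trig mode, trans-fused to the cyclopentane. C7 is set by the adjacent C8 centre: in the chair-like transition state the C8–H eclipses the enone (allylic strain) and the enol ester arm lies pseudo-equatorial, so the acetonyl group ends trans to that arm. The step needs site selectivity between the two alkenes on C8 and between C6 and the vinylogous C4 radical site: the nucleophilic acyl radical prefers the electron-poor enone over the electron-rich enol ester, and closure from C4 would give a strained trans-fused bicyclo[3.3.0]octane because the C3a and C8a arms are trans. The (Z) geometry fixed in steps 8 and 14 holds C6 cis to C3a as the ring requires.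

Step 16
Reactants: 27 tert-butyl ester of the target
Product: 28 CNP0290717.1
Conditions: ZnBr2, CH2Cl2, rt
Reagents that add atoms: none
Why: Lewis acid cleavage of the tert-butyl ester (the chelating β-keto ester is activated and isobutene is lost) frees the acid without base or strong protic acid, so the enol ester, the γ-epimerisable C3a and the tertiary alcohol should survive, and the α-alkylidene β-keto acid cannot decarboxylate.

**Compound list**
Note on 11–27: the cyclopentane carries the C4 arm (on C3a), the oxygenated isopropyl group (on C3) and the C8a methyl on one face, and C8 on the other face; at C8 the two arms are arranged as in the target (the CIP letter changes with the arms).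

1 | (S)-α-terpineol, 2-[(1S)-4-methylcyclohex-3-en-1-yl]propan-2-ol | CC1=CC[C@H](CC1)C(C)(C)O | starting material
2 | triethyl({2-[(1S)-4-methylcyclohex-3-en-1-yl]propan-2-yl}oxy)silane | CC1=CC[C@H](CC1)C(C)(C)O[Si](CC)(CC)CC | intermediate
3 | secondary ozonide of 2 (1,2,4-trioxolane across the former ring alkene, mixture at the new centres) | CC12CC[C@H](C(C)(C)O[Si](CC)(CC)CC)CC(O1)OO2 | intermediate
4 | (3S)-6-oxo-3-[2-(triethylsilyloxy)propan-2-yl]heptanal | O=CC[C@H](CCC(C)=O)C(C)(C)O[Si](CC)(CC)CC | intermediate
5 | (5S)-2-methyl-5-[2-(triethylsilyloxy)propan-2-yl]cyclopent-1-ene-1-carbaldehyde | O=CC1=C(C)CC[C@@H]1C(C)(C)O[Si](CC)(CC)CC | intermediate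
6 | allylmagnesium bromide | C=CC[Mg]Br | starting material
7 | 1-{(5S)-2-methyl-5-[2-(triethylsilyloxy)propan-2-yl]cyclopent-1-en-1-yl}but-3-en-1-ol, both carbinol epimers | C=CCC(O)C1=C(C)CC[C@@H]1C(C)(C)O[Si](CC)(CC)CC | intermediate
8 | acrolein diethyl acetal (3,3-diethoxyprop-1-ene) | C=CC(OCC)OCC | starting material
9 | (3E)-5,5-diethoxy-1-{(5S)-2-methyl-5-[2-(triethylsilyloxy)propan-2-yl]cyclopent-1-en-1-yl}pent-3-en-1-ol, both carbinol epimers | CCOC(OCC)/C=C/CC(O)C1=C(C)CC[C@@H]1C(C)(C)O[Si](CC)(CC)CC | intermediate
10 | potassium alkoxide of 9 | CCOC(OCC)/C=C/CC([O-])C1=C(C)CC[C@@H]1C(C)(C)O[Si](CC)(CC)CC.[K+] | intermediate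
11 | potassium enolate after the oxy-Cope step: exocyclic C3a=C4 enolate, C3 silyloxyisopropyl, C8a methyl, C8 = CH(CH=CH2)CH(OEt)2 | [K+].[O-]C=C1[C@@H](C(C)(C)O[Si](CC)(CC)CC)CC[C@]1(C)[C@H](C=C)C(OCC)OCC | intermediate
12 | aldehyde from protonation of 11, both C3a epimers | O=CC1[C@@H](C(C)(C)O[Si](CC)(CC)CC)CC[C@]1(C)[C@H](C=C)C(OCC)OCC | intermediate
13 | cis-fused lactol, 6-(1,1-diethoxybut-3-en-2-yl)-3,3,6-trimethylhexahydro-1H-cyclopenta[c]furan-1-ol: C4 hemiacetal closed by the C3 hydroxyisopropyl oxygen, C8a methyl on the face of the furan ring, anomer mixture | OC1OC(C)(C)[C@H]2CC[C@](C)([C@H](C=C)C(OCC)OCC)[C@@H]12 | intermediate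
14 | tert-butyl (triphenyl-λ5-phosphanylidene)acetate | CC(C)(C)OC(=O)C=P(c1ccccc1)(c1ccccc1)c1ccccc1 | starting material
15 | tert-butyl iodo(triphenyl-λ5-phosphanylidene)acetate | CC(C)(C)OC(=O)C(I)=P(c1ccccc1)(c1ccccc1)c1ccccc1 | intermediate
16 | tert-butyl (2Z)-2-iodo-3-(cyclopentyl)prop-2-enoate: C3 free hydroxyisopropyl, C8 = CH(CH=CH2)CH(OEt)2, iodine cis to C3a | CC(C)(C)OC(=O)/C(I)=C/[C@H]1[C@@H](C(C)(C)O)CC[C@]1(C)[C@H](C=C)C(OCC)OCC | intermediate
17 | as 16 with C8 = CH(CH=CH2)CHO | CC(C)(C)OC(=O)/C(I)=C/[C@H]1[C@@H](C(C)(C)O)CC[C@]1(C)[C@H](C=C)C=O | intermediate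
18 | 2-(dichloromethyl)-4,4,5,5-tetramethyl-1,3,2-dioxaborolane | ClC(Cl)B1OC(C)(C)C(C)(C)O1 | starting material
19 | as 16 with C8 = CH(CH=CH2)[(E)-CH=CH–B(pin)] | CC(C)(C)OC(=O)/C(I)=C/[C@H]1[C@@H](C(C)(C)O)CC[C@]1(C)[C@H](C=C)/C=C/B1OC(C)(C)C(C)(C)O1 | intermediate
20 | as 16 with C8 = CH(CH=CH2)[(E)-CH=CH–BF3K] | CC(C)(C)OC(=O)/C(I)=C/[C@H]1[C@@H](C(C)(C)O)CC[C@]1(C)[C@H](C=C)/C=C/[B-](F)(F)F.[K+] | intermediate
21 | 3-methylbut-2-enoic acid | CC(C)=CC(=O)O | starting material
22 | as 16 with C8 = CH(CH=CH2)[(E)-CH=CH–O–CO–CH=CMe2] | CC(C)(C)OC(=O)/C(I)=C/[C@H]1[C@@H](C(C)(C)O)CC[C@]1(C)[C@H](C=C)/C=C/OC(=O)C=C(C)C | intermediate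
23 | but-3-en-2-one | CC(=O)C=C | starting material
24 | as 22 with the vinyl group replaced by (E)-CH=CH–CO–CH3 | CC(C)(C)OC(=O)/C(I)=C/[C@H]1[C@@H](C(C)(C)O)CC[C@]1(C)[C@H](/C=C/C(C)=O)/C=C/OC(=O)C=C(C)C | intermediate
25 | as 24 with iodine replaced by C(=O)SePh (selenoester cis to C3a, tert-butyl ester trans) | CC(C)(C)OC(=O)/C(C(=O)[Se]c1ccccc1)=C/[C@H]2[C@@H](C(C)(C)O)CC[C@]2(C)[C@H](/C=C/C(C)=O)/C=C/OC(=O)C=C(C)C | intermediate
26 | C6 acyl radical from 25 | CC(C)(C)OC(=O)/C([C]=O)=C/[C@H]1[C@@H](C(C)(C)O)CC[C@]1(C)[C@H](/C=C/C(C)=O)/C=C/OC(=O)C=C(C)C | intermediate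
27 | tert-butyl ester of the target | CC(=O)C[C@@H]1C(=O)C(C(=O)OC(C)(C)C)=C[C@H]2[C@@H](C(C)(C)O)CC[C@]2(C)[C@H]1/C=C/OC(=O)C=C(C)C | intermediate
28 | CNP0290717.1, (3S,3aS,7S,8S,8aS)-3-(2-hydroxypropan-2-yl)-8a-methyl-8-{(E)-2-[(3-methylbut-2-enoyl)oxy]ethenyl}-6-oxo-7-(2-oxopropyl)-1,2,3,3a,6,7,8,8a-octahydroazulene-5-carboxylic acid | CC(=O)C[C@@H]1C(=O)C(C(=O)O)=C[C@H]2[C@@H](C(C)(C)O)CC[C@]2(C)[C@H]1/C=C/OC(=O)C=C(C)C | target

**Count and risks**
Total step count: 16. Longest linear sequence: 15 steps (steps 1 to 6 and 8 to 16); step 7 is a one-step branch.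

Step 15. Hydrogen transfer to the acyl radical, from the silane or within the molecule from the doubly allylic C8–H, may outrun the slow 7-exo closure and give uncyclised aldehyde. The fallback sets out from 24 and returns at 27. Hydroxycarbonylation (Pd(OAc)2, PPh3, CO, KOAc, DMF/H2O) should give the half acid F1 with the CO2H cis to C3a. Deoxygenative photoredox generation of the same acyl radical (fac-Ir(ppy)3, PPh3, 2,6-lutidine, MeCN, blue light) then works with no hydrogen-atom donor in solution, and the cyclised α-keto radical is reduced to the enolate and protonated to give 27.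

Step 6. Loss of the allyl unit from the alkoxide (retro-allylation) or reaction through a boat or syn-face transition state may lower the yield and the C8/C8a selectivity. The fallback sets out from 9 and returns at 13. Silylation (TMSCl, imidazole) gives the trimethylsilyl ether F2. A neutral thermal oxy-Cope rearrangement (PhMe, 200 °C, sealed tube) gives the trimethylsilyl enol ether F3. TBAF under the conditions of step 6 removes both silyl groups and funnels the aldehyde into lactol 13.

Step 12. Protodeboronation or homocoupling of the hindered alkenylboron may compete with slow C–O bond formation. The fallback sets out from 17 and returns at 22, bypassing 19 and 20. The phosphonium salt {[(3-methylbut-2-enoyl)oxy]methyl}(triphenyl)phosphonium chloride F4 is made from PPh3 and chloromethyl 3-methylbut-2-enoate. Its ylide (KN(SiMe3)2, THF, −78 °C) is used in a Wittig reaction of the Anders–Gaßner type on aldehyde 17, and the (E)-isomer 22 is separated from the (Z)-isomer.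

Further compounds
F1 | step 15 | half acid from 24: iodine replaced by CO2H (cis to C3a), tert-butyl ester trans | CC(C)(C)OC(=O)/C(C(=O)O)=C/[C@H]1[C@@H](C(C)(C)O)CC[C@]1(C)[C@H](/C=C/C(C)=O)/C=C/OC(=O)C=C(C)C
F2 | step 6 | trimethylsilyl ether of 9 | CCOC(OCC)/C=C/CC(O[Si](C)(C)C)C1=C(C)CC[C@@H]1C(C)(C)O[Si](CC)(CC)CC
F3 | step 6 | trimethylsilyl enol ether corresponding to enolate 11 | C[Si](C)(C)OC=C1[C@@H](C(C)(C)O[Si](CC)(CC)CC)CC[C@]1(C)[C@H](C=C)C(OCC)OCC
F4 | step 12 | {[(3-methylbut-2-enoyl)oxy]methyl}(triphenyl)phosphonium chloride | CC(C)=CC(=O)OC[P+](c1ccccc1)(c1ccccc1)c1ccccc1.[Cl-]
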